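**Plan**

- Numbering (furo[3,4-c]furan-1-one): C1 lactone carbonyl, O2, C3 (trihydroxyphenyl), C3a, C4H2, O5, C6 (catechol), C6a. Enabling feature: C3a is β to the ring oxygen O5 through C4, and C6 is benzylic. C3a can therefore be a β-metaloxy radical born from a C3a–C4 oxirane, and C6 the benzylic end of a styrene C6a=C6.
- Cuts: five aryl O–Si bonds; the C1 lactone back to a C1 methyl acetal; then O5–C6 and C3a–C6a together, which opens both rings to an acyclic mixed acetal; then the acetal bond O2–C1, which separates an epoxy carbinol (C3, C3a, C4) from a cinnamaldehyde acetal (C1, C6a, C6).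
- Forward: the two silylated benzaldehydes are elaborated separately (vinyl addition and epoxidation; Wittig and acetalisation) and joined by acetal exchange. One titanium/iodine operation closes ring A (C1, O2, C3, C3a, C6a) and then ring B (C3a, C4, O5, C6, C6a). Hydrolysis, lactol oxidation and desilylation finish.
- Stereochemistry: C3 comes from a Sharpless kinetic resolution with D-(−)-tartrate; C3a, C6a and C6 follow from C3 by substrate control in the cascade; the C1 epimers are inconsequential.

Key step: step 8

Remark: TBSO = tert-butyldimethylsilyloxy; the oxirane carbon of 5 loses its configuration in the C3a radical, so only the carbinol centre has to be homochiral; cyclopentadienyl rings of titanium compounds are drawn sigma-bonded in SMILES.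

**Route**

Step 1
Reactants: 1 3,4,5-trihydroxybenzaldehyde
Product: 2 3,4,5-tris(TBSO)benzaldehyde
Conditions: TBSCl (3.6 equiv), imidazole (7 equiv), DMF, 0 °C → rt
Reagents that add atoms: tert-butyldimethylsilyl chloride, CC(C)(C)[Si](C)(C)Cl
Why: Imidazole-assisted O-silylation of phenols leaves the aldehyde alone, and silyl ethers are chosen because they can be removed at the end without hydrogenolysis or Lewis acid, either of which would break the benzylic C3–O2 and C6–O5 bonds.

Step 2
Reactants: 2 3,4,5-tris(TBSO)benzaldehyde; 3 vinylmagnesium bromide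
Product: 4 (±)-1-[3,4,5-tris(TBSO)phenyl]prop-2-en-1-ol
Conditions: THF, −78 → 0 °C; aq. NH4Cl
Reagents that add atoms: none
Why: Grignard 1,2-addition to an aryl aldehyde is tolerated by aryl silyl ethers at low temperature, and the racemic carbinol formed is resolved in the next step.

Step 3
Reactants: 4 (±)-1-[3,4,5-tris(TBSO)phenyl]prop-2-en-1-ol
Product: 5 (R)-[(S)-oxiran-2-yl][3,4,5-tris(TBSO)phenyl]methanol (erythro epoxy alcohol)
Conditions: Ti(OiPr)4 (0.2 equiv), D-(−)-diisopropyl tartrate (0.24 equiv), tBuOOH (0.45 equiv, isooctane), 4 Å MS, CH2Cl2, −20 °C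
Reagents that add atoms: tert-butyl hydroperoxide, CC(C)(C)OO
Why: In this Sharpless kinetic resolution the (S)-carbinol should be the fast-reacting enantiomer with the D-(−)-tartrate and be epoxidised to the erythro epoxy alcohol while the (R)-carbinol stays behind, less than half an equivalent of oxidant keeping the epoxide enantiomerically clean; the carbinol centre becomes C3.

Step 4
Reactants: 6 3,4-dihydroxybenzaldehyde
Product: 7 3,4-bis(TBSO)benzaldehyde
Conditions: TBSCl (2.4 equiv), imidazole (5 equiv), DMF, 0 °C → rt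
Reagents that add atoms: tert-butyldimethylsilyl chloride, CC(C)(C)[Si](C)(C)Cl
Why: Same phenol silylation as in step 1, so that one fluoride treatment unmasks all five phenols at the end.

Step 5
Reactants: 7 3,4-bis(TBSO)benzaldehyde; 8 (triphenylphosphoranylidene)acetaldehyde
Product: 9 (E)-3-[3,4-bis(TBSO)phenyl]prop-2-enal
Conditions: toluene, 80 °C (1.05 equiv of 8)
Reagents that add atoms: none
Why: Wittig olefination with the stabilised formylmethylene ylide gives the (E)-enal, and only a slight excess of ylide is used to limit a second homologation.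

Step 6
Reactants: 9 (E)-3-[3,4-bis(TBSO)phenyl]prop-2-enal
Product: 10 4-[(E)-3,3-dimethoxyprop-1-enyl]-1,2-bis(TBSO)benzene (dimethyl acetal of 9)
Conditions: HC(OMe)3, PPTS (cat.), MeOH, rt; Et3N quench
Reagents that add atoms: trimethyl orthoformate, COC(OC)OC
Why: Acid-catalysed acetalisation with orthoformate as water scavenger converts conjugated aldehydes cleanly with retention of the E geometry, and aryl silyl ethers resist the weak acid.

Step 7
Reactants: 5 erythro epoxy alcohol; 10 dimethyl acetal of 9
Product: 11 mixed methyl acetal, (E)-3-[3,4-bis(TBSO)phenyl]-1-methoxyprop-2-enyl ether of 5 (both epimers at the acetal carbon)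
Conditions: 10 (2.5 equiv), PPTS (5 mol%), 5 Å MS, toluene, rt → 40 °C; Et3N quench, Et3N-deactivated silica
Reagents that add atoms: none
Why: In this acid-catalysed transacetalisation PPTS ionises 10 to an alkoxyallyl cation stabilised by the electron-rich arene, 5 adds at the acetal carbon, and excess 10 plus sieves that take up methanol drive the exchange towards the mixed acetal without touching the stereocentres of 5.

Step 8
Reactants: 11 mixed methyl acetal
Product: 14 (3S,3aR,6S,6aS)-6-[3,4-bis(TBSO)phenyl]-1-methoxy-3-[3,4,5-tris(TBSO)phenyl]tetrahydro-1H,3H-furo[3,4-c]furan (C1 epimers), via C6-titanium C4-titanoxy cyclisation intermediate 12 (not isolated), via C6 benzylic iodide C4 titanium alkoxide 13 (not isolated)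
Conditions: Cp2TiCl (2.5 equiv, from Cp2TiCl2 and Zn dust in THF, decanted) added slowly to 11, THF, rt; then I2 (1.5 equiv), THF, rt → 60 °C
Reagents that add atoms: none
Why: Cp2TiCl (trivalent titanium) transfers one electron to the oxirane and opens it to the secondary β-titanoxy radical at C3a, which adds to C6a of the styrene; the benzylic C6 radical is captured by a second Cp2TiCl to give 12, iodine turns the C6–Ti bond into the iodide 13, and the C4 titanium alkoxide displaces it. The closest known reaction type is the Cp2TiCl-induced radical cyclisation of epoxy cinnamyl ethers followed by iodine, which gives 2,6-diaryl furofurans; here the allylic ether carbon carries one more methoxy group, so that C1 emerges as an acetal. Ring A (C1, O2, C3, C3a, C6a) closes by radical 5-exo-trig addition and ring B (C3a, C4, O5, C6, C6a) by 5-exo-tet substitution at the benzylic iodide with much carbocation character. C3a and C6a are set by the C3 centre in a chair-like Beckwith–Houk transition state with the C3 aryl pseudo-equatorial (aryl trans to the C4 arm, C4 arm cis to the styrenyl carbon, hence a cis ring fusion), and C6 is set in the etherification, where the cation-like benzylic carbon can only bridge cis and places its aryl on the convex face. The step needs cyclisation to outrun reduction of the C3a radical by a second trivalent titanium (which would deoxygenate), secured by the fast 5-exo addition to a styrene and slow addition of the reagent, and it needs the acetal to survive, which the weakly Lewis acidic THF-solvated titanium and zinc halides should allow. Both C1 epimers are carried on because C1 becomes the carbonyl, and the configuration of the oxirane carbon is erased in the radical.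

Step 9
Reactants: 14 1-methoxy furofuran (C1 epimers)
Product: 15 (3S,3aR,6S,6aS)-6-[3,4-bis(TBSO)phenyl]-3-[3,4,5-tris(TBSO)phenyl]tetrahydro-1H,3H-furo[3,4-c]furan-1-ol (lactol, both anomers)
Conditions: 1 M aq. HCl/THF (1:5), 0 °C → rt
Reagents that add atoms: water, O
Why: Acid-catalysed hydrolysis of a 2-methoxytetrahydrofuran runs through the ring oxocarbenium ion under conditions that aryl silyl ethers resist, and the contact is kept short and cold so that neither benzylic ether ionises nor C6a epimerises through the open hydroxy aldehyde.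

Step 10
Reactants: 15 lactol
Product: 16 (3S,3aR,6S,6aS)-6-[3,4-bis(TBSO)phenyl]-3-[3,4,5-tris(TBSO)phenyl]tetrahydro-1H,3H-furo[3,4-c]furan-1-one
Conditions: Ag2CO3 on Celite (5 equiv), toluene, 90 °C
Reagents that add atoms: none
Why: The Fétizon oxidation converts lactols into lactones on a neutral surface, so silyl ethers, benzylic ethers and the C6a centre (held in the cis-fused bicycle) should be unaffected.

Step 11
Reactants: 16 pentakis-silylated lactone
Product: 17 (3S,3aR,6S,6aS)-6-(3,4-dihydroxyphenyl)-3-(3,4,5-trihydroxyphenyl)tetrahydro-1H,3H-furo[3,4-c]furan-1-one (CNP0290035.1)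
Conditions: Bu4NF (6 equiv), AcOH (6 equiv), THF, 0 °C → rt, argon
Reagents that add atoms: none
Why: Fluoride cleaves the aryl O–Si bonds, and acetic acid keeps the liberated phenols protonated, which should suppress quinone-methide formation at the para-hydroxybenzylic C3 and C6 centres and autoxidation of the catechol and pyrogallol rings.

**Compound list**

1 | 3,4,5-trihydroxybenzaldehyde | O=Cc1cc(O)c(O)c(O)c1 | starting material
2 | 3,4,5-tris(TBSO)benzaldehyde | O=Cc1cc(O[Si](C)(C)C(C)(C)C)c(O[Si](C)(C)C(C)(C)C)c(O[Si](C)(C)C(C)(C)C)c1 | intermediate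
3 | vinylmagnesium bromide | C=C[Mg]Br | starting material
4 | (±)-1-[3,4,5-tris(TBSO)phenyl]prop-2-en-1-ol | C=CC(O)c1cc(O[Si](C)(C)C(C)(C)C)c(O[Si](C)(C)C(C)(C)C)c(O[Si](C)(C)C(C)(C)C)c1 | intermediate
5 | (R)-[(S)-oxiran-2-yl][3,4,5-tris(TBSO)phenyl]methanol | O[C@H](c1cc(O[Si](C)(C)C(C)(C)C)c(O[Si](C)(C)C(C)(C)C)c(O[Si](C)(C)C(C)(C)C)c1)[C@@H]1CO1 | intermediate
6 | 3,4-dihydroxybenzaldehyde | O=Cc1ccc(O)c(O)c1 | starting material
7 | 3,4-bis(TBSO)benzaldehyde | O=Cc1ccc(O[Si](C)(C)C(C)(C)C)c(O[Si](C)(C)C(C)(C)C)c1 | intermediate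
8 | (triphenylphosphoranylidene)acetaldehyde | O=CC=P(c1ccccc1)(c1ccccc1)c1ccccc1 | starting material
9 | (E)-3-[3,4-bis(TBSO)phenyl]prop-2-enal | O=C/C=C/c1ccc(O[Si](C)(C)C(C)(C)C)c(O[Si](C)(C)C(C)(C)C)c1 | intermediate
10 | 4-[(E)-3,3-dimethoxyprop-1-enyl]-1,2-bis(TBSO)benzene | COC(OC)/C=C/c1ccc(O[Si](C)(C)C(C)(C)C)c(O[Si](C)(C)C(C)(C)C)c1 | intermediate
11 | mixed methyl acetal of 9 with 5 (both acetal epimers; key-step precursor) | COC(O[C@H](c1cc(O[Si](C)(C)C(C)(C)C)c(O[Si](C)(C)C(C)(C)C)c(O[Si](C)(C)C(C)(C)C)c1)[C@@H]1CO1)/C=C/c1ccc(O[Si](C)(C)C(C)(C)C)c(O[Si](C)(C)C(C)(C)C)c1 | intermediate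
12 | ring A closed: 2-methoxytetrahydrofuran with C4H2–O–TiCp2Cl and C6H(aryl)–TiCp2Cl (C1 and C6 epimers) | COC1O[C@H](c2cc(O[Si](C)(C)C(C)(C)C)c(O[Si](C)(C)C(C)(C)C)c(O[Si](C)(C)C(C)(C)C)c2)[C@@H](CO[Ti](Cl)(C2C=CC=C2)C2C=CC=C2)[C@H]1C(c1ccc(O[Si](C)(C)C(C)(C)C)c(O[Si](C)(C)C(C)(C)C)c1)[Ti](Cl)(C1C=CC=C1)C1C=CC=C1 | intermediate (not isolated)
13 | as 12 with C6–I in place of C6–Ti (C1 and C6 epimers) | COC1O[C@H](c2cc(O[Si](C)(C)C(C)(C)C)c(O[Si](C)(C)C(C)(C)C)c(O[Si](C)(C)C(C)(C)C)c2)[C@@H](CO[Ti](Cl)(C2C=CC=C2)C2C=CC=C2)[C@H]1C(I)c1ccc(O[Si](C)(C)C(C)(C)C)c(O[Si](C)(C)C(C)(C)C)c1 | intermediate (not isolated)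
14 | (3S,3aR,6S,6aS)-6-[3,4-bis(TBSO)phenyl]-1-methoxy-3-[3,4,5-tris(TBSO)phenyl]tetrahydro-1H,3H-furo[3,4-c]furan (C1 epimers; key-step product) | COC1O[C@H](c2cc(O[Si](C)(C)C(C)(C)C)c(O[Si](C)(C)C(C)(C)C)c(O[Si](C)(C)C(C)(C)C)c2)[C@H]2CO[C@H](c3ccc(O[Si](C)(C)C(C)(C)C)c(O[Si](C)(C)C(C)(C)C)c3)[C@@H]12 | intermediate
15 | corresponding furo[3,4-c]furan-1-ol (lactol, both anomers) | OC1O[C@H](c2cc(O[Si](C)(C)C(C)(C)C)c(O[Si](C)(C)C(C)(C)C)c(O[Si](C)(C)C(C)(C)C)c2)[C@H]2CO[C@H](c3ccc(O[Si](C)(C)C(C)(C)C)c(O[Si](C)(C)C(C)(C)C)c3)[C@@H]12 | intermediate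
16 | (3S,3aR,6S,6aS)-6-[3,4-bis(TBSO)phenyl]-3-[3,4,5-tris(TBSO)phenyl]tetrahydro-1H,3H-furo[3,4-c]furan-1-one | O=C1O[C@H](c2cc(O[Si](C)(C)C(C)(C)C)c(O[Si](C)(C)C(C)(C)C)c(O[Si](C)(C)C(C)(C)C)c2)[C@H]2CO[C@H](c3ccc(O[Si](C)(C)C(C)(C)C)c(O[Si](C)(C)C(C)(C)C)c3)[C@@H]12 | intermediate
17 | (3S,3aR,6S,6aS)-6-(3,4-dihydroxyphenyl)-3-(3,4,5-trihydroxyphenyl)tetrahydro-1H,3H-furo[3,4-c]furan-1-one | O=C1O[C@H](c2cc(O)c(O)c(O)c2)[C@H]2CO[C@H](c3ccc(O)c(O)c3)[C@@H]12 | target

**Step count**

Total: 11 steps. Longest linear sequence: 8 steps (1, 2, 3, 7, 8, 9, 10, 11); the branch 4, 5, 6 joins at step 7 and is equally long.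

**Steps most likely to fail**

Step 8. The C3a radical may be reduced by a second trivalent titanium before it cyclises, which leads to deoxygenation. The allylic acetal may ionise under the titanium and zinc halides. At the iodide stage, elimination to the benzylidene compound may compete with etherification. Fallback, from 11 back to 14: run the titanium step in its reductive mode and close ring B in a separate operation. Cp2TiCl followed by an aqueous NaH2PO4 quench should protonate the benzylic C6–Ti bond and give the monocyclic (2RS)-2-methoxy-3-[3,4-bis(TBSO)benzyl]-4-(hydroxymethyl)-5-[3,4,5-tris(TBSO)phenyl]tetrahydrofuran F1. A Suárez-type hypoiodite reaction (PhI(OAc)2, I2, cyclohexane/CH2Cl2, visible light) then generates the C4 alkoxy radical, which abstracts the benzylic C6 hydrogen through a six-membered transition state. Oxidation of the C6 radical and capture by the oxygen closes O5–C6 with the aryl on the convex face and returns to 14.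

Step 7. Acid may open or ionise the benzylic epoxy carbinol, the exchange may run on to the symmetrical acetal of two molecules of 5, the alcohol may attack the benzylic end of the alkoxyallyl cation, and the product may hydrolyse on silica. Fallback, from 10 (with 5) back to 11: activate the acetal under basic conditions instead of with a Brønsted acid. Et3SiOTf and 2,4,6-collidine in CH2Cl2 at 0 °C should convert 10 into the N-(1-methoxyallyl)collidinium triflate F2, which is treated in the same flask with 5 to give 11 without the epoxide ever meeting acid.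

Step 11. Phenoxide formed during fluoride treatment may expel O2 or O5 through a quinone methide (epimerisation or ring opening at C3 or C6), and the free catechol and pyrogallol rings may autoxidise during work-up and chromatography. Fallback, from 16 back to 17: exchange the protecting groups before unmasking. CsF and Ac2O in DMF should desilylate and acetylate in one operation, so that no free phenoxide persists, and give the pentaacetate F3, which can be purified without precautions. NH4OAc in aqueous MeOH at rt then removes the aryl acetates under near-neutral conditions and gives 17.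

**Further compounds**

F1 | step 8 | (2RS)-2-methoxy-3-[3,4-bis(TBSO)benzyl]-4-(hydroxymethyl)-5-[3,4,5-tris(TBSO)phenyl]tetrahydrofuran (ring A closed, C6 as CH2) | COC1O[C@H](c2cc(O[Si](C)(C)C(C)(C)C)c(O[Si](C)(C)C(C)(C)C)c(O[Si](C)(C)C(C)(C)C)c2)[C@@H](CO)[C@H]1Cc1ccc(O[Si](C)(C)C(C)(C)C)c(O[Si](C)(C)C(C)(C)C)c1
F2 | step 7 | 1-[(E)-3-[3,4-bis(TBSO)phenyl]-1-methoxyprop-2-enyl]-2,4,6-trimethylpyridinium triflate | COC(/C=C/c1ccc(O[Si](C)(C)C(C)(C)C)c(O[Si](C)(C)C(C)(C)C)c1)[n+]1c(C)cc(C)cc1C.[O-]S(=O)(=O)C(F)(F)F
F3 | step 11 | pentaacetate of 17 | O=C1O[C@H](c2cc(OC(C)=O)c(OC(C)=O)c(OC(C)=O)c2)[C@H]2CO[C@H](c3ccc(OC(C)=O)c(OC(C)=O)c3)[C@@H]12
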